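**Plan**

Numbering: C1 is the ring carbinol carrying the crotonyl chain (C2–C4, methyl C15), C5 the ester CH, C6 the lactone O–CH, C7 the fusion CH, C8 the CH2, C9 the CHOH, C10 the CH with methyl C14, C11–C13 the methylene lactone arm; β is the ring face of the C5 oxygen (C7–C11 and the C9 oxygen are also β; the C6 oxygen, C10 methyl and C1 hydroxyl are α). The feature used: C5 and C6 are neighbouring carbinol carbons with trans oxygens and C5 is allylic to C1–C2, so C5 can be the nucleophilic γ carbon of a (Z)-γ-alkoxyallylstannane whose alkene reappears as an exocyclic C1=C2 methylene, the latent hydroxy ketone.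
Cuts, in retrosynthetic order: the C13 methylene, the C5 ester, C2–C3 (propenyl) and the C1/C2 oxygens; then C5–C6 together with the O–C12 bond of the five-membered ring; then C1–C5 and C1=C2 (alkoxymethyl ketone, methylenation), C9–C10 (aldol) and C7–C8 (allylation).
Forward: the chain C12–C11–C7(–C6)–C8–C9–C10–C1(=C2)–C5 is built linearly; one flask then closes the seven-membered carbocycle and, after it, the oxygen five-membered ring; side chain and acyl group follow.
Two adjustments: C12 is carried as a dimethyl acetal, because no carboxylic ester survives the sec-BuLi step that makes the stannane, so the second ring closes as the lactol and is oxidised to the lactone one step later; and the lactone methylene is carried as its dimethylamine adduct until the penultimate step.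
Stereochemistry: C7 and C9/C10 from two oxazolidinone auxiliaries; C5 and C6 from the Z enol ether and an all-pseudo-equatorial chair-like transition state in the ring closure; C1 from osmylation anti to the C5 OMOM group; the acyl centre from (R)-2-methylbutanoic acid.

Key step: step 15

Remark: lactol 31 (anomers), the amine adducts 35 to 45 (C11 epimers) and carbinol 40 (C2 epimers) are carried as mixtures at centres that are removed later; their SMILES leave these centres open.

**Route**

Step 1
Reactants: 1 methyl 4,4-dimethoxybutanoate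
Product: 2 potassium 4,4-dimethoxybutanoate
Conditions: KOH (1.0 equiv), MeOH/H2O, rt; evaporate, dry azeotropically
Reagents that add atoms: potassium hydroxide, [K+].[OH-]
Why: Ester saponification by hydroxide is routine, and the acid is kept as its potassium salt because the free γ,γ-dimethoxy acid would close to a pseudo-ester on acidification.

Step 2
Reactants: 2 potassium 4,4-dimethoxybutanoate; 3 (R)-4-benzyloxazolidin-2-one
Product: 5 (R)-4-benzyl-3-(4,4-dimethoxybutanoyl)oxazolidin-2-one, via mixed pivalic anhydride 4 (not isolated)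
Conditions: tBuCOCl, THF, −20 °C; then 3, LiCl, Et3N, −20 °C → rt
Reagents that add atoms: (R)-4-benzyloxazolidin-2-one (3), O=C1N[C@H](Cc2ccccc2)CO1
Why: N-Acylation of an oxazolidinone through a mixed pivalic anhydride (LiCl/Et3N activation) is standard, the nucleophile attacking the unhindered carbonyl of the anhydride.

Step 3
Reactants: 5 (R)-4-benzyl-3-(4,4-dimethoxybutanoyl)oxazolidin-2-one; 6 allyl iodide
Product: 8 (R)-4-benzyl-3-[(R)-2-(2,2-dimethoxyethyl)pent-4-enoyl]oxazolidin-2-one, via sodium Z-enolate 7 (not isolated)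
Conditions: NaN(SiMe3)2, THF, −78 °C; then allyl iodide, −78 → −45 °C
Reagents that add atoms: allyl iodide (6), C=CCI
Why: Evans asymmetric alkylation: the chelated Z enolate is allylated on the face away from the benzyl group of the (R)-auxiliary, which sets C7.

Step 4
Reactants: 8 (R)-4-benzyl-3-[(R)-2-(2,2-dimethoxyethyl)pent-4-enoyl]oxazolidin-2-one
Product: 9 (R)-2-(2,2-dimethoxyethyl)pent-4-en-1-ol
Conditions: LiBH4, MeOH (1 equiv), Et2O, 0 °C; aq. NaOH work-up
Reagents that add atoms: none
Why: Reductive cleavage of the imide by LiBH4 (hydride attack at the exocyclic carbonyl) gives the C6 alcohol without epimerising C7 or touching the acetal, and the auxiliary is recovered.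

Step 5
Reactants: 9 (R)-2-(2,2-dimethoxyethyl)pent-4-en-1-ol
Product: 10 {[(R)-2-(2,2-dimethoxyethyl)pent-4-en-1-yl]oxy}triethylsilane
Conditions: Et3SiCl, imidazole, CH2Cl2, 0 °C
Reagents that add atoms: chlorotriethylsilane, CC[Si](Cl)(CC)CC
Why: Silyl ether formation caps the hydroxyl before traces of acid can close it onto the acetal, and a primary TES ether can later be removed by fluoride beside a secondary TBS ether.

Step 6
Reactants: 10 {[(R)-2-(2,2-dimethoxyethyl)pent-4-en-1-yl]oxy}triethylsilane
Product: 12 (R)-5,5-dimethoxy-3-[(triethylsilyloxy)methyl]pentanal, via ozonide 11 (not isolated)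
Conditions: O3, CH2Cl2, −78 °C (to first blue colour); then PPh3, −78 °C → rt
Reagents that add atoms: ozone, [O-][O+]=O
Why: Ozonolysis with reductive work-up (Criegee mechanism) cleaves the only alkene to the C9 aldehyde, and the brief exposure leaves the acetal and silyl ether intact.

Step 7
Reactants: 12 (R)-5,5-dimethoxy-3-[(triethylsilyloxy)methyl]pentanal; 13 (S)-4-benzyl-3-propionyloxazolidin-2-one
Product: 15 (S)-4-benzyl-3-[(2S,3R,5R)-3-hydroxy-7,7-dimethoxy-2-methyl-5-[(triethylsilyloxy)methyl]heptanoyl]oxazolidin-2-one, via dibutylboron Z-enolate 14 (not isolated)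
Conditions: Bu2BOTf, iPr2NEt, CH2Cl2, 0 °C; then 12, −78 → 0 °C; pH 7 buffer, MeOH, H2O2, 0 °C
Reagents that add atoms: (S)-4-benzyl-3-propionyloxazolidin-2-one (13), CCC(=O)N1[C@@H](Cc2ccccc2)COC1=O
Why: Evans syn aldol: the Z boron enolate reacts through a Zimmerman–Traxler chair in which the (S)-auxiliary fixes the enolate face, giving the (2S,3R) syn adduct that is C10/C9, the remote C7 centre having no say.

Step 8
Reactants: 15 the syn aldol imide
Product: 16 (2S,3R,5R)-3-hydroxy-N,7,7-trimethoxy-N,2-dimethyl-5-[(triethylsilyloxy)methyl]heptanamide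
Conditions: Me3Al, MeNHOMe·HCl, THF, −20 → 0 °C; aqueous work-up
Reagents that add atoms: N,O-dimethylhydroxylamine hydrochloride, CNOC.Cl
Why: Weinreb transamidation by the aluminium amide is directed to the exocyclic carbonyl by the free β-hydroxyl, and the acetal and TES ether are stable at 0 °C.

Step 9
Reactants: 16 the β-hydroxy Weinreb amide
Product: 17 (2S,3R,5R)-3-(tert-butyldimethylsilyloxy)-N,7,7-trimethoxy-N,2-dimethyl-5-[(triethylsilyloxy)methyl]heptanamide
Conditions: tBuMe2SiCl, imidazole, DMAP (cat.), DMF, 35 °C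
Reagents that add atoms: tert-butylchlorodimethylsilane, CC(C)(C)[Si](C)(C)Cl
Why: Silylation with the chloride and imidazole protects C9 and avoids the silyl triflate, which with a pyridine base can cleave dimethyl acetals.

Step 10
Reactants: 17 the silylated Weinreb amide; 18 tributyl[(methoxymethoxy)methyl]stannane
Product: 20 (3S,4R,6R)-4-(tert-butyldimethylsilyloxy)-8,8-dimethoxy-1-(methoxymethoxy)-3-methyl-6-[(triethylsilyloxy)methyl]octan-2-one, via (methoxymethoxy)methyllithium 19 (not isolated)
Conditions: 18, nBuLi, THF, −78 °C; then 17, −78 °C; aq. NH4Cl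
Reagents that add atoms: tributyl[(methoxymethoxy)methyl]stannane (18), CCCC[Sn](CCCC)(CCCC)COCOC
Why: Weinreb ketone synthesis: tin–lithium exchange gives the α-alkoxymethyllithium, which adds only once because the chelated tetrahedral intermediate lasts until work-up, bringing in C5 with its MOM-protected oxygen.

Step 11
Reactants: 20 the MOM-oxymethyl ketone; 21 methyltriphenylphosphonium bromide
Product: 23 (3R,4R,6R)-4-(tert-butyldimethylsilyloxy)-8,8-dimethoxy-2-[(methoxymethoxy)methyl]-3-methyl-6-[(triethylsilyloxy)methyl]oct-1-ene, via methylenetriphenylphosphorane 22 (not isolated)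
Conditions: Ph3PCH3Br, KN(SiMe3)2, THF, 0 °C; then 20, −78 → 0 °C
Reagents that add atoms: methyltriphenylphosphonium bromide (21), C[P+](c1ccccc1)(c1ccccc1)c1ccccc1.[Br-]
Why: Wittig methylenation installs C2, the activated α-alkoxy ketone adding the salt-free ylide faster than it enolises so that C10 is retained.

Step 12
Reactants: 23 the 2-substituted allyl MOM ether; 24 tributyltin chloride
Product: 26 tributyl{(Z)-2-[(2R,3R,5R)-3-(tert-butyldimethylsilyloxy)-7,7-dimethoxy-5-[(triethylsilyloxy)methyl]heptan-2-yl]-3-(methoxymethoxy)prop-2-en-1-yl}stannane, via lithiated allyl ether 25 (not isolated)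
Conditions: sec-BuLi (1.3 equiv), THF, −78 °C, 30 min; then Bu3SnCl, −78 °C
Reagents that add atoms: tributyltin chloride (24), CCCC[Sn](Cl)(CCCC)CCCC
Why: α-Lithiation of an allyl MOM ether followed by γ-stannylation: the oxygen-chelated allyllithium holds the Z (endo-oxygen) form and tin enters at the unsubstituted terminus C2, and the substrate carries only ethers and an acetal, so nothing else reacts with the base.

Step 13
Reactants: 26 the (Z)-γ-(methoxymethoxy)allylstannane with C6 OTES
Product: 27 the same stannane with a free C6 primary alcohol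
Conditions: Bu4NF/AcOH (1:1), THF, 0 °C
Reagents that add atoms: none
Why: Fluoride desilylation removes the primary TES ether far faster than the hindered secondary TBS ether, and the buffered medium spares the stannane and the γ-hydroxy acetal.

Step 14
Reactants: 27 the C6 alcohol
Product: 28 the C6 aldehyde: (R)-configured C7 bearing the 2,2-dimethoxyethyl arm, C9 OTBS, C10 methyl and the (Z)-C1(CH2SnBu3)=C5H(OMOM) unit
Conditions: SO3·pyridine, DMSO, iPr2NEt, CH2Cl2, 0 °C
Reagents that add atoms: none
Why: Parikh–Doering oxidation is non-acidic and tolerated by γ-alkoxyallylstannanes, and the aldehyde is used at once so that C7 does not epimerise.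

Step 15
Reactants: 28 the aldehyde acetal with the (Z)-γ-(methoxymethoxy)allylstannane
Product: 31 trans-fused lactol (C12 hemiacetal; C5 β-OMOM; C6 α-O; C9 β-OTBS; C10 α-methyl; exocyclic C1=C2), via hydroxy acetal 29 (not isolated), via cyclic methyl acetal 30 (not isolated)
Conditions: BF3·OEt2 (2 equiv), CH2Cl2, −78 °C; then 1 M aq. HCl/THF, 0 °C
Reagents that add atoms: water, O
Why: BF3 binds the C6 aldehyde and the enol-ether carbon C5 attacks it in an SE2' sense with anti loss of tin from C2, which moves the double bond to the exocyclic C1=C2 position; this is the Lewis acid promoted intramolecular addition of a γ-alkoxyallylstannane to an aldehyde, known to give cyclic 1,2-diol monoethers with trans oxygens. The carbocycle closes in a 7-exo-trig mode at the carbonyl, and on acidic work-up the new C6 hydroxyl captures the oxocarbenium ion of the C12 acetal in a 5-exo-trig closure, the methyl acetal then being hydrolysed to the lactol. C5 is controlled by the Z enol ether, which holds the OMOM group anti to the C1–C10 ring bond and so pseudo-equatorial, and C6 by the open transition state with the BF3-bound oxygen pseudo-equatorial, which gives the syn (ring trans) diol monoether. The aldehyde face is chosen by C7 (C11 branch anti to the forming bond and pseudo-equatorial), so the C6 oxygen ends trans to C11, in the same chair-like array that keeps the C9 OTBS and C10 methyl groups pseudo-equatorial. The step needs chemoselectivity for the aldehyde over the acetal, secured by BF3·OEt2 at −78 °C, which does not ionise a dimethyl acetal, and an unepimerised C7, secured by the freshly made aldehyde. The anomeric centre at C12 forms as a mixture and is erased in the next step.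

Step 16
Reactants: 31 the trans-fused lactol
Product: 32 trans-fused γ-lactone with C5 β-OMOM, C9 β-OTBS, C10 α-methyl and the exocyclic C1=C2 methylene
Conditions: Pr4N[RuO4] (5 mol %), N-methylmorpholine N-oxide, 4 Å MS, CH2Cl2, rt
Reagents that add atoms: none
Why: Ley–Griffith oxidation converts the lactol to the lactone under neutral conditions that leave the alkene, MOM and TBS groups alone.

Step 17
Reactants: 32 the lactone; 33 N,N-dimethylmethyleneiminium iodide
Product: 35 C11 (dimethylamino)methyl lactone (Mannich base), via lithium enolate 34 (not isolated)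
Conditions: LiN(SiMe3)2, THF, −78 °C; then CH2=NMe2+ I−, −78 → 0 °C
Reagents that add atoms: N,N-dimethylmethyleneiminium iodide (33), C=[N+](C)C.[I-]
Why: Mannich reaction of the lactone enolate (C11 is the only acidic position) with the preformed iminium salt brings in C13, and the amine adduct serves as a protected α-methylene lactone through the oxidations that follow.

Step 18
Reactants: 35 the Mannich base
Product: 36 C1,C2 diol (C1 hydroxyl α, C2 hydroxymethyl β)
Conditions: OsO4 (5 mol %), N-methylmorpholine N-oxide, acetone/H2O, rt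
Reagents that add atoms: N-methylmorpholine N-oxide, C[N+]1([O-])CCOCC1; water, O
Why: Upjohn dihydroxylation of the only alkene should occur on the α face, anti to the allylic C5 OMOM oxygen as is usual for allylic ethers, which sets C1.

Step 19
Reactants: 36 the diol
Product: 37 C1 α-hydroxy C2 aldehyde
Conditions: SO3·pyridine, DMSO, iPr2NEt, CH2Cl2, 0 °C
Reagents that add atoms: none
Why: Parikh–Doering oxidation takes the primary alcohol to the aldehyde, the tertiary C1 hydroxyl being unoxidisable and activated DMSO not cleaving glycols.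

Step 20
Reactants: 37 the hydroxy aldehyde; 38 (E)-1-bromoprop-1-ene
Product: 40 C2 allylic alcohol carrying the (E)-propenyl group, via propenylchromium dichloride 39 (not isolated)
Conditions: CrCl2 (6 equiv), NiCl2 (2 mol %), DMSO, rt
Reagents that add atoms: (E)-1-bromoprop-1-ene (38), C/C=C/Br
Why: Nozaki–Hiyama–Kishi coupling: zerovalent nickel (from NiCl2 and divalent chromium) inserts into the C–Br bond with retention, and the alkenyl group passes to trivalent chromium and adds only to the aldehyde, the lactone, free hydroxyl and amine being tolerated.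

Step 21
Reactants: 40 the allylic alcohol
Product: 41 C1 α-hydroxy (E)-crotonyl ketone
Conditions: Dess–Martin periodinane, pyridine, CH2Cl2, 0 °C → rt
Reagents that add atoms: none
Why: Dess–Martin oxidation converts the secondary allylic alcohol to the enone and cannot touch the tertiary hydroxyl.

Step 22
Reactants: 41 the enone with C5 OMOM
Product: 42 the C5 alcohol
Conditions: Me2BBr (4 equiv), CH2Cl2, −78 °C; then THF/aq. NaHCO3
Reagents that add atoms: none
Why: Lewis acid cleavage of the MOM acetal by Me2BBr at −78 °C (the bromomethyl ether is hydrolysed on work-up) spares the TBS ether, lactone and enone, the excess allowing for binding to the amine.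

Step 23
Reactants: 42 the C5 alcohol; 43 (R)-2-methylbutanoic acid
Product: 44 C5 (R)-2-methylbutanoate
Conditions: DCC, DMAP, CH2Cl2, 0 °C → rt
Reagents that add atoms: (R)-2-methylbutanoic acid (43), CC[C@@H](C)C(=O)O
Why: Steglich esterification acylates the secondary C5 hydroxyl in preference to the tertiary C1 hydroxyl and carries the α-stereocentre of the acid through unchanged.

Step 24
Reactants: 44 the ester amine
Product: 46 C9 TBS ether of the target (α-methylene lactone revealed), via quaternary ammonium iodide 45 (not isolated)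
Conditions: MeI, CH2Cl2, rt; then aq. NaHCO3, rt
Reagents that add atoms: none
Why: N-Methylation followed by Hofmann-type (E1cB) elimination of trimethylamine from the β-ammonio lactone unveils the C11=C13 methylene under conditions harmless to the enone and ester.

Step 25
Reactants: 46 the C9 TBS ether
Product: 47 the target, (1S,5S,6R,7R,9R,10S) with the (R)-2-methylbutanoate
Conditions: HF (48 % aq.), MeCN, 0 °C → rt
Reagents that add atoms: none
Why: Acidic fluoride desilylation frees the C9 hydroxyl without affecting the base-sensitive methylene lactone, enone and ester.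

**Compound list**

1 | methyl 4,4-dimethoxybutanoate | COC(=O)CCC(OC)OC | starting material
2 | potassium 4,4-dimethoxybutanoate | [K+].[O-]C(=O)CCC(OC)OC | intermediate
3 | (R)-4-benzyloxazolidin-2-one | O=C1N[C@H](Cc2ccccc2)CO1 | starting material
4 | mixed pivalic anhydride (not isolated) | CC(C)(C)C(=O)OC(=O)CCC(OC)OC | intermediate
5 | (R)-4-benzyl-3-(4,4-dimethoxybutanoyl)oxazolidin-2-one | COC(OC)CCC(=O)N1[C@H](Cc2ccccc2)COC1=O | intermediate
6 | allyl iodide | C=CCI | starting material
7 | sodium Z-enolate of 5 (not isolated) | [Na+].[O-]/C(=C\CC(OC)OC)N1[C@H](Cc2ccccc2)COC1=O | intermediate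
8 | (R)-4-benzyl-3-[(R)-2-(2,2-dimethoxyethyl)pent-4-enoyl]oxazolidin-2-one | O=C(N1[C@H](Cc2ccccc2)COC1=O)[C@@H](CC(OC)OC)CC=C | intermediate
9 | (R)-2-(2,2-dimethoxyethyl)pent-4-en-1-ol | OC[C@@H](CC(OC)OC)CC=C | intermediate
10 | {[(R)-2-(2,2-dimethoxyethyl)pent-4-en-1-yl]oxy}triethylsilane | CC[Si](CC)(CC)OC[C@@H](CC(OC)OC)CC=C | intermediate
11 | ozonide (1,2,4-trioxolane) of 10 (not isolated) | CC[Si](CC)(CC)OC[C@@H](CC(OC)OC)CC1OCOO1 | intermediate
12 | (R)-5,5-dimethoxy-3-[(triethylsilyloxy)methyl]pentanal | CC[Si](CC)(CC)OC[C@@H](CC(OC)OC)CC=O | intermediate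
13 | (S)-4-benzyl-3-propionyloxazolidin-2-one | CCC(=O)N1[C@@H](Cc2ccccc2)COC1=O | starting material
14 | dibutylboron Z-enolate of 13 (not isolated) | CCCCB(CCCC)O/C(=C\C)N1[C@@H](Cc2ccccc2)COC1=O | intermediate
15 | (S)-4-benzyl-3-[(2S,3R,5R)-3-hydroxy-7,7-dimethoxy-2-methyl-5-[(triethylsilyloxy)methyl]heptanoyl]oxazolidin-2-one | O=C(N1[C@@H](Cc2ccccc2)COC1=O)[C@@H](C)[C@H](O)C[C@@H](CO[Si](CC)(CC)CC)CC(OC)OC | intermediate
16 | (2S,3R,5R)-3-hydroxy-N,7,7-trimethoxy-N,2-dimethyl-5-[(triethylsilyloxy)methyl]heptanamide | CON(C)C(=O)[C@@H](C)[C@H](O)C[C@@H](CO[Si](CC)(CC)CC)CC(OC)OC | intermediate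
17 | (2S,3R,5R)-3-(tert-butyldimethylsilyloxy)-N,7,7-trimethoxy-N,2-dimethyl-5-[(triethylsilyloxy)methyl]heptanamide | CON(C)C(=O)[C@@H](C)[C@H](O[Si](C)(C)C(C)(C)C)C[C@@H](CO[Si](CC)(CC)CC)CC(OC)OC | intermediate
18 | tributyl[(methoxymethoxy)methyl]stannane | CCCC[Sn](CCCC)(CCCC)COCOC | starting material
19 | (methoxymethoxy)methyllithium (not isolated) | [Li]COCOC | intermediate
20 | (3S,4R,6R)-4-(tert-butyldimethylsilyloxy)-8,8-dimethoxy-1-(methoxymethoxy)-3-methyl-6-[(triethylsilyloxy)methyl]octan-2-one | COCOCC(=O)[C@@H](C)[C@H](O[Si](C)(C)C(C)(C)C)C[C@@H](CO[Si](CC)(CC)CC)CC(OC)OC | intermediate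
21 | methyltriphenylphosphonium bromide | C[P+](c1ccccc1)(c1ccccc1)c1ccccc1.[Br-] | starting material
22 | methylenetriphenylphosphorane (not isolated) | C=P(c1ccccc1)(c1ccccc1)c1ccccc1 | intermediate
23 | (3R,4R,6R)-4-(tert-butyldimethylsilyloxy)-8,8-dimethoxy-2-[(methoxymethoxy)methyl]-3-methyl-6-[(triethylsilyloxy)methyl]oct-1-ene | COCOCC(=C)[C@@H](C)[C@H](O[Si](C)(C)C(C)(C)C)C[C@@H](CO[Si](CC)(CC)CC)CC(OC)OC | intermediate
24 | tributyltin chloride | CCCC[Sn](Cl)(CCCC)CCCC | starting material
25 | lithiated allyl ether from 23, drawn as the α-lithio form (not isolated) | [Li]C(OCOC)C(=C)[C@@H](C)[C@H](O[Si](C)(C)C(C)(C)C)C[C@@H](CO[Si](CC)(CC)CC)CC(OC)OC | intermediate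
26 | tributyl{(Z)-2-[(2R,3R,5R)-3-(tert-butyldimethylsilyloxy)-7,7-dimethoxy-5-[(triethylsilyloxy)methyl]heptan-2-yl]-3-(methoxymethoxy)prop-2-en-1-yl}stannane | CC[Si](CC)(CC)OC[C@@H](CC(OC)OC)C[C@@H](O[Si](C)(C)C(C)(C)C)[C@H](C)/C(C[Sn](CCCC)(CCCC)CCCC)=C/OCOC | intermediate
27 | C6 primary alcohol of 26 (TES removed) | OC[C@@H](CC(OC)OC)C[C@@H](O[Si](C)(C)C(C)(C)C)[C@H](C)/C(C[Sn](CCCC)(CCCC)CCCC)=C/OCOC | intermediate
28 | C6 aldehyde with C12 dimethyl acetal, C9 OTBS and the (Z)-γ-(methoxymethoxy)allylstannane | O=C[C@@H](CC(OC)OC)C[C@@H](O[Si](C)(C)C(C)(C)C)[C@H](C)/C(C[Sn](CCCC)(CCCC)CCCC)=C/OCOC | intermediate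
29 | cycloheptanol hydroxy acetal: C5–C6 bond formed, C6 α-OH, C5 β-OMOM, exocyclic C1=C2 (not isolated) | COC(OC)C[C@H]1C[C@@H](O[Si](C)(C)C(C)(C)C)[C@H](C)C(=C)[C@@H](OCOC)[C@@H]1O | intermediate
30 | trans-fused cyclic methyl acetal at C12 (not isolated) | COC1O[C@@H]2[C@@H](C1)C[C@@H](O[Si](C)(C)C(C)(C)C)[C@H](C)C(=C)[C@H]2OCOC | intermediate
31 | trans-fused lactol (C12 hemiacetal, anomers) with C5 β-OMOM, C9 β-OTBS, C10 α-methyl, exocyclic C1=C2 | OC1O[C@@H]2[C@@H](C1)C[C@@H](O[Si](C)(C)C(C)(C)C)[C@H](C)C(=C)[C@H]2OCOC | intermediate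
32 | trans-fused γ-lactone with C5 β-OMOM, C9 β-OTBS, C10 α-methyl, exocyclic C1=C2 | O=C1O[C@@H]2[C@@H](C1)C[C@@H](O[Si](C)(C)C(C)(C)C)[C@H](C)C(=C)[C@H]2OCOC | intermediate
33 | N,N-dimethylmethyleneiminium iodide | C=[N+](C)C.[I-] | starting material
34 | lithium enolate of lactone 32 (not isolated) | [Li+].[O-]C1=C[C@H]2C[C@@H](O[Si](C)(C)C(C)(C)C)[C@H](C)C(=C)[C@@H](OCOC)[C@@H]2O1 | intermediate
35 | C11 (dimethylamino)methyl lactone (Mannich base, C11 epimers) | CN(C)CC1C(=O)O[C@@H]2[C@@H]1C[C@@H](O[Si](C)(C)C(C)(C)C)[C@H](C)C(=C)[C@H]2OCOC | intermediate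
36 | C1 α-hydroxy, C2 hydroxymethyl diol of 35 | CN(C)CC1C(=O)O[C@@H]2[C@@H]1C[C@@H](O[Si](C)(C)C(C)(C)C)[C@H](C)[C@@](O)(CO)[C@H]2OCOC | intermediate
37 | C1 α-hydroxy C2 aldehyde | CN(C)CC1C(=O)O[C@@H]2[C@@H]1C[C@@H](O[Si](C)(C)C(C)(C)C)[C@H](C)[C@@](O)(C=O)[C@H]2OCOC | intermediate
38 | (E)-1-bromoprop-1-ene | C/C=C/Br | starting material
39 | (E)-prop-1-enylchromium dichloride (not isolated) | C/C=C/[Cr](Cl)Cl | intermediate
40 | C2 allylic alcohol with (E)-propenyl group (C2 epimers) | CN(C)CC1C(=O)O[C@@H]2[C@@H]1C[C@@H](O[Si](C)(C)C(C)(C)C)[C@H](C)[C@@](O)(C(O)/C=C/C)[C@H]2OCOC | intermediate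
41 | C1 α-hydroxy (E)-crotonyl ketone with C5 OMOM | CN(C)CC1C(=O)O[C@@H]2[C@@H]1C[C@@H](O[Si](C)(C)C(C)(C)C)[C@H](C)[C@@](O)(C(=O)/C=C/C)[C@H]2OCOC | intermediate
42 | C5 alcohol (MOM removed) | CN(C)CC1C(=O)O[C@@H]2[C@@H]1C[C@@H](O[Si](C)(C)C(C)(C)C)[C@H](C)[C@@](O)(C(=O)/C=C/C)[C@H]2O | intermediate
43 | (R)-2-methylbutanoic acid | CC[C@@H](C)C(=O)O | starting material
44 | C5 (R)-2-methylbutanoate, amine adduct | CN(C)CC1C(=O)O[C@@H]2[C@@H]1C[C@@H](O[Si](C)(C)C(C)(C)C)[C@H](C)[C@@](O)(C(=O)/C=C/C)[C@H]2OC(=O)[C@H](C)CC | intermediate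
45 | quaternary trimethylammonium iodide of 44 (not isolated) | C[N+](C)(C)CC1C(=O)O[C@@H]2[C@@H]1C[C@@H](O[Si](C)(C)C(C)(C)C)[C@H](C)[C@@](O)(C(=O)/C=C/C)[C@H]2OC(=O)[C@H](C)CC.[I-] | intermediate
46 | C9 TBS ether of the target | C=C1C(=O)O[C@@H]2[C@@H]1C[C@@H](O[Si](C)(C)C(C)(C)C)[C@H](C)[C@@](O)(C(=O)/C=C/C)[C@H]2OC(=O)[C@H](C)CC | intermediate
47 | CNP0331957.3 | C=C1C(=O)O[C@@H]2[C@@H]1C[C@@H](O)[C@H](C)[C@@](O)(C(=O)/C=C/C)[C@H]2OC(=O)[C@H](C)CC | target

**Step count and risks**

Total steps: 25. Longest linear sequence: 25 steps, from 1 to 47.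

Steps most likely to fail:

1. Step 15. Simple diastereoselection or facial control may erode, so that the aldehyde is attacked on its other face and the C6 oxygen ends cis to the C5 oxygen.

2. Step 12. sec-BuLi may deprotonate elsewhere, tin may enter at the α carbon, or the Z geometry may be lost. The fallback sets out from Weinreb amide 17 and makes the same stannane by a 1,3-tin shift instead of a lithiation.
   - [(4-Methoxybenzyloxy)methyl]lithium (from the tributylstannane and nBuLi) gives the PMB-oxymethyl ketone F1.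
   - Wittig methylenation gives the allyl PMB ether F2.
   - DDQ (CH2Cl2, pH 7 buffer) frees the allylic alcohol F3.
   - MnO2 gives the 2-substituted acrolein F4.
   - Bu3SnLi (from Bu3SnH and LiN(iPr)2, THF, −78 °C) adds 1,2 to give the α-hydroxystannane F5.
   - F5 is capped in the same flask with MOMCl and iPr2NEt as the α-(methoxymethoxy)allylstannane F6.
   - BF3·OEt2 in CH2Cl2 at −78 °C moves tin to the terminal carbon by the known intermolecular anti SE2' shift of α-alkoxyallylstannanes, which gives the (Z)-γ isomer 26, where the route is rejoined.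

3. Step 18. OsO4 may attack the β face, or both faces, because the C10 methyl group lies on the α face. The fallback sets out from Mannich base 35 and adds carbon instead of oxygen to C1. Lemieux–Johnson cleavage (OsO4 cat., NaIO4, 2,6-lutidine, dioxane/H2O) gives the C1 ketone F7. CH2=CHMgBr with CeCl3 (THF, −78 °C) adds only to the ketone; if it uses the same more open β face, it places carbon β and the hydroxyl α, giving the vinyl carbinol F8. A second OsO4/NaIO4 cleavage of the vinyl group gives hydroxy aldehyde 37, where the route is rejoined.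

**Further compounds**

F1 | step 12 | PMB-oxymethyl ketone | COc1ccc(COCC(=O)[C@@H](C)[C@H](O[Si](C)(C)C(C)(C)C)C[C@@H](CO[Si](CC)(CC)CC)CC(OC)OC)cc1
F2 | step 12 | 2-substituted allyl PMB ether | COc1ccc(COCC(=C)[C@@H](C)[C@H](O[Si](C)(C)C(C)(C)C)C[C@@H](CO[Si](CC)(CC)CC)CC(OC)OC)cc1
F3 | step 12 | 2-substituted allylic alcohol | OCC(=C)[C@@H](C)[C@H](O[Si](C)(C)C(C)(C)C)C[C@@H](CO[Si](CC)(CC)CC)CC(OC)OC
F4 | step 12 | 2-substituted acrolein | O=CC(=C)[C@@H](C)[C@H](O[Si](C)(C)C(C)(C)C)C[C@@H](CO[Si](CC)(CC)CC)CC(OC)OC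
F5 | step 12 | α-hydroxyallylstannane (C5 epimers) | OC([Sn](CCCC)(CCCC)CCCC)C(=C)[C@@H](C)[C@H](O[Si](C)(C)C(C)(C)C)C[C@@H](CO[Si](CC)(CC)CC)CC(OC)OC
F6 | step 12 | α-(methoxymethoxy)allylstannane (C5 epimers) | COCOC([Sn](CCCC)(CCCC)CCCC)C(=C)[C@@H](C)[C@H](O[Si](C)(C)C(C)(C)C)C[C@@H](CO[Si](CC)(CC)CC)CC(OC)OC
F7 | step 18 | C1 ketone of the Mannich base | CN(C)CC1C(=O)O[C@@H]2[C@@H]1C[C@@H](O[Si](C)(C)C(C)(C)C)[C@H](C)C(=O)[C@H]2OCOC
F8 | step 18 | C1 α-hydroxy β-vinyl carbinol | CN(C)CC1C(=O)O[C@@H]2[C@@H]1C[C@@H](O[Si](C)(C)C(C)(C)C)[C@H](C)[C@@](O)(C=C)[C@H]2OCOC
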